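The flavanone is cut across O1–C2 and C3–C4 of ring C. These two bonds leave ring A at C8a and C4a, and O1=C8a–C4a=C4 is the heterodiene of an ortho-quinone methide. Its chiral-acid-controlled inverse-demand (4+2) cycloaddition with styrene closes ring C, brings in C2, C3 and the phenyl group, sets C2, and delivers C4 as a methyl ether one oxidation step below the ketone. The precursor is a geranylated salicylaldehyde, made from 3,5-dimethoxyphenol with use of its mirror symmetry, whose single free phenol lies para to the geranyl group and therefore must become O1. Hydrolysis, oxidation and chelation-directed C5 demethylation finish the synthesis.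

Key step: step 5

Remarks on the chemistry:
- Geranyl stands for (2E)-3,7-dimethylocta-2,6-dien-1-yl; atom and ring labels are those of the flavanone.
- Assumption: the sense of induction of the chiral acid in step 5 cannot be fixed in advance. The (S)-acid is written; its mirror image is used, with nothing else changed, if the first analysis shows the (2R) series.
- Design choice: both oxygens flanking the geranyl group stay methylated until the last step. Any other group on the C5 oxygen would make the two ortho positions of the phenol formylated in step 4 unequal and cost several steps of differentiation.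

Step 1
Reactants: 1 3,5-dimethoxyphenol
Product: 2 (3,5-dimethoxyphenoxy)triisopropylsilane
Conditions: TIPSCl, imidazole, DMF, rt
Reagents that add atoms: triisopropylsilyl chloride, CC(C)[Si](Cl)(C(C)C)C(C)C
Why: O-silylation of a phenol; the bulky silyl ether withstands n-BuLi and is a poor ortho director, so the site between the two methoxy groups remains the metalation site for step 2.

Step 2
Reactants: 2 (3,5-dimethoxyphenoxy)triisopropylsilane; 3 geranyl bromide
Product: 5 (4-geranyl-3,5-dimethoxyphenoxy)triisopropylsilane, via aryllithium 4 (not isolated)
Conditions: n-BuLi, THF, 0 °C → rt; then geranyl bromide, −78 °C → rt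
Reagents that add atoms: none
Why: Directed ortho-metalation at the carbon flanked by two methoxy groups, then SN2 alkylation of the aryllithium at the primary allylic bromide, which keeps the E-alkene and places geranyl para to the silyloxy group.

Step 3
Reactants: 5 (4-geranyl-3,5-dimethoxyphenoxy)triisopropylsilane
Product: 6 4-geranyl-3,5-dimethoxyphenol
Conditions: TBAF, THF, 0 °C
Reagents that add atoms: none
Why: Fluoride-induced cleavage of the aryl silyl ether, to which alkenes and methyl ethers are inert.

Step 4
Reactants: 6 4-geranyl-3,5-dimethoxyphenol
Product: 8 3-geranyl-6-hydroxy-2,4-dimethoxybenzaldehyde, via hydroxymethyl phenol 7 (not isolated)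
Conditions: MgCl2, Et3N, (CH2O)n, MeCN, reflux
Reagents that add atoms: paraformaldehyde (reacts as formaldehyde), C=O
Why: Casnati–Skattebøl ortho-formylation, in which the magnesium phenoxide delivers formaldehyde to the ortho carbon and a second formaldehyde oxidises the benzylic alkoxide by hydride transfer; the two ortho positions are equivalent by symmetry, so one aldehyde should form, and the non-acidic medium spares the geranyl alkenes.

Step 5
Reactants: 8 3-geranyl-6-hydroxy-2,4-dimethoxybenzaldehyde; 9 styrene; 10 trimethyl orthoformate
Product: 13 (2S,4S)-6-geranyl-4,5,7-trimethoxy-2-phenylchroman, via dimethyl acetal 11 (not isolated), via ortho-quinone methide 12 (not isolated)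
Conditions: styrene (5 equiv), HC(OMe)3 (1.5 equiv), (S)-3,3'-bis(2,4,6-triisopropylphenyl)-1,1'-binaphthyl-2,2'-diyl N-triflylphosphoramide (5 mol%), 5 Å MS, CH2Cl2, −40 °C, slow addition of 8
Reagents that add atoms: none
Why: The acid and orthoformate 10 turn 8 into acetal 11, which loses methanol to give the O-protonated ortho-quinone methide 12 (a methoxy-stabilised benzylic oxocarbenium ion) as a contact ion pair with the chiral phosphoramide anion; styrene then adds across O1=C8a–C4a=C4 in an asynchronous inverse-electron-demand hetero-Diels–Alder reaction, its CH2 carbon bonding to C4 while the developing benzylic cation is taken up by the phenolic oxygen. The closest known reaction types are the achiral acid-promoted cycloaddition of salicylaldehyde-acetal-derived ortho-quinone methides with styrenes to 4-alkoxy-2-arylchromans and the N-triflylphosphoramide-catalysed enantioselective (4+2) cycloaddition of ortho-quinone methides with styrenes; enantiocontrol with an alkoxy-substituted quinone methide and unsubstituted styrene lies at the limit of what these cover, which is why the risk of the route is placed here. Ring C closes as a six-membered (4+2) annulation in which C3–C4 forms ahead of O1–C2, the second bond being the collapse of O1 onto the benzylic C2 cation in the stepwise limit. C2 is set by the chiral anion, which is hydrogen-bonded to the phenolic OH and leaves one face of the planar cation open, so that one enantiotopic face of the styrene CH carbon meets O1; C4 follows from the endo placement of phenyl (2,4-cis expected) and needs no control because it is oxidised in step 7. Regioselectivity (CH2 of styrene to C4, phenyl on C2) follows from the polarisation of styrene and of the cation, and O1 can only be the oxygen para to geranyl because the other two oxygens are methylated. Chemoselectivity over the geranyl alkenes and over Friedel–Crafts attack by the electron-rich C8–H is served by the low temperature, by an acid strong enough to ionise the acetal but not to protonate a trisubstituted alkene, by excess styrene and by slow addition of 8.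

Step 6
Reactants: 13 (2S,4S)-6-geranyl-4,5,7-trimethoxy-2-phenylchroman
Product: 14 (2S)-6-geranyl-5,7-dimethoxy-2-phenylchroman-4-ol (mixture of C4 epimers)
Conditions: aq. HCl (0.1 M), THF, 0 °C → rt
Reagents that add atoms: water, O
Why: SN1 solvolysis of a benzylic methyl ether, whose C4 cation is stabilised by the ortho and para oxygens of ring A and is captured by the large excess of water; C2 is not on the ionisation path and should keep its configuration, and C4 needs no control.

Step 7
Reactants: 14 (2S)-6-geranyl-5,7-dimethoxy-2-phenylchroman-4-ol
Product: 15 (2S)-6-geranyl-5,7-dimethoxy-2-phenylchroman-4-one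
Conditions: Dess–Martin periodinane, pyridine, CH2Cl2, 0 °C → rt
Reagents that add atoms: none
Why: Dess–Martin oxidation of a secondary benzylic alcohol under buffered, near-neutral conditions; both C4 epimers converge on one ketone, trisubstituted alkenes and aryl ethers are inert to the reagent, and the weak base should not open ring C by retro-oxa-Michael reaction.

Step 8
Reactants: 15 (2S)-6-geranyl-5,7-dimethoxy-2-phenylchroman-4-one
Product: 16 (2S)-6-geranylpinostrobin [(2S)-6-geranyl-5-hydroxy-7-methoxy-2-phenylchroman-4-one]
Conditions: MgI2·OEt2, THF, 50 °C; then cold aq. NH4Cl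
Reagents that add atoms: none
Why: Chelation-controlled O-demethylation, in which magnesium held between the C4 carbonyl oxygen and the peri C5 methoxy oxygen activates only that methyl group for SN2 attack by iodide, so the non-chelating C7 methoxy group survives; the mild Lewis acid without protic acid should leave the geranyl alkenes and the C2–O1 bond untouched.

Compound list
1 | 3,5-dimethoxyphenol | COc1cc(O)cc(OC)c1 | starting material
2 | (3,5-dimethoxyphenoxy)triisopropylsilane | COc1cc(O[Si](C(C)C)(C(C)C)C(C)C)cc(OC)c1 | intermediate
3 | geranyl bromide, (2E)-1-bromo-3,7-dimethylocta-2,6-diene | BrC/C=C(\C)CCC=C(C)C | starting material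
4 | [2,6-dimethoxy-4-(triisopropylsilyloxy)phenyl]lithium | [Li]c1c(OC)cc(O[Si](C(C)C)(C(C)C)C(C)C)cc1OC | intermediate (not isolated)
5 | (4-geranyl-3,5-dimethoxyphenoxy)triisopropylsilane | COc1cc(O[Si](C(C)C)(C(C)C)C(C)C)cc(OC)c1C/C=C(\C)CCC=C(C)C | intermediate
6 | 4-geranyl-3,5-dimethoxyphenol | COc1cc(O)cc(OC)c1C/C=C(\C)CCC=C(C)C | intermediate
7 | 4-geranyl-2-(hydroxymethyl)-3,5-dimethoxyphenol | COc1cc(O)c(CO)c(OC)c1C/C=C(\C)CCC=C(C)C | intermediate (not isolated)
8 | 3-geranyl-6-hydroxy-2,4-dimethoxybenzaldehyde | COc1cc(O)c(C=O)c(OC)c1C/C=C(\C)CCC=C(C)C | intermediate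
9 | styrene | C=Cc1ccccc1 | starting material
10 | trimethyl orthoformate | COC(OC)OC | starting material
11 | 2-(dimethoxymethyl)-4-geranyl-3,5-dimethoxyphenol | COc1cc(O)c(C(OC)OC)c(OC)c1C/C=C(\C)CCC=C(C)C | intermediate (not isolated)
12 | 4-geranyl-3,5-dimethoxy-6-(methoxymethylidene)cyclohexa-2,4-dien-1-one (neutral form; O-protonated and ion-paired in the flask) | COC=C1C(=O)C=C(OC)C(C/C=C(\C)CCC=C(C)C)=C1OC | intermediate (not isolated)
13 | (2S,4S)-6-geranyl-4,5,7-trimethoxy-2-phenylchroman (2,4-cis) | COc1cc2c(c(OC)c1C/C=C(\C)CCC=C(C)C)[C@@H](OC)C[C@@H](c1ccccc1)O2 | intermediate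
14 | (2S)-6-geranyl-5,7-dimethoxy-2-phenylchroman-4-ol (C4 epimers, C4 left undefined) | COc1cc2c(c(OC)c1C/C=C(\C)CCC=C(C)C)C(O)C[C@@H](c1ccccc1)O2 | intermediate
15 | (2S)-6-geranyl-5,7-dimethoxy-2-phenylchroman-4-one | COc1cc2c(c(OC)c1C/C=C(\C)CCC=C(C)C)C(=O)C[C@@H](c1ccccc1)O2 | intermediate
16 | (2S)-6-geranylpinostrobin | COc1cc2c(c(O)c1C/C=C(\C)CCC=C(C)C)C(=O)C[C@@H](c1ccccc1)O2 | target

Total step count: 8. Longest linear sequence: 8 steps (1 to 16).

Steps most likely to fail

Step 5. The chiral anion may discriminate poorly between the faces of a styrene that offers no binding handle, so that C2 forms with low selectivity; the cation may also be diverted into alkylation of an electron-rich ring carbon. The fallback replaces asymmetric induction by resolution and uses known chemistry. It sets out from 8, 9 and 10: an achiral acid (Sc(OTf)3, CH2Cl2, −20 °C, larger excess of styrene, higher dilution) should give the racemic 2,4-cis-6-geranyl-4,5,7-trimethoxy-2-phenylchroman F1. Hydrolysis and Dess–Martin oxidation as in steps 6 and 7 should give the racemic 4-ol F2 and the racemic ketone F3. Kinetic resolution of F3 by asymmetric transfer hydrogenation (RuCl(p-cymene)[(R,R)-TsDPEN], HCO2H/Et3N 5:2, CH2Cl2, rt, run slightly past half conversion) should reduce the (2R)-ketone faster, because for it the hydride face chosen by the catalyst is also the one that leads to the 2,4-cis alcohol. This gives the (2R,4R)-6-geranyl-5,7-dimethoxy-2-phenylchroman-4-ol F4 and leaves the (2S)-ketone, which is separated on silica. The fallback comes back to the route at 15.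

Step 6. The benzylic C4 cation may lose a proton from C3 (elimination to the 2H-chromene) or be captured by C8 of a second molecule faster than by water. The fallback changes from solvolysis to oxidation and sets out from 13: DDQ (1.2 equiv) in CH2Cl2/pH 7 buffer at 0 °C should abstract hydride from C4–H, which is benzylic and alpha to oxygen; hydration of the resulting oxocarbenium ion and loss of methanol should give the ketone directly. No new compound is made (F0), step 7 is skipped, and the fallback comes back to the route at 15.

Step 2. Metalation may occur next to the silyloxy group and be followed by migration of silicon from oxygen to carbon, or n-BuLi may attack silicon. The fallback brings in the phenol oxygen after the geranyl group and sets out from 3. Purchased 1,3-dimethoxybenzene F5 has only one doubly activated site; n-BuLi (THF, 0 °C → rt) should give 2,6-dimethoxyphenyllithium F6, which is alkylated by 3 to 2-geranyl-1,3-dimethoxybenzene F7. Sterically controlled C–H borylation ([Ir(OMe)(cod)]2, 4,4'-di-tert-butyl-2,2'-bipyridine, B2pin2, THF, 60 °C) should go to the only ring C–H with two hydrogen neighbours, para to geranyl, and give 2-(4-geranyl-3,5-dimethoxyphenyl)-4,4,5,5-tetramethyl-1,3,2-dioxaborolane F8. Oxidation with NaBO3·4H2O (THF/H2O, rt) should give the phenol; steps 1 to 3 are replaced and the fallback comes back to the route at 6.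

Step 8 is judged next in line. It is kept out of the three because chelation-directed 5-O-demethylation of flavanones with MgI2 is established chemistry that tolerates prenyl-type side chains.

Further compounds
F1 | step 5 | racemic 2,4-cis-6-geranyl-4,5,7-trimethoxy-2-phenylchroman | COc1cc2c(c(OC)c1C/C=C(\C)CCC=C(C)C)C(OC)CC(c1ccccc1)O2
F2 | step 5 | racemic 6-geranyl-5,7-dimethoxy-2-phenylchroman-4-ol | COc1cc2c(c(OC)c1C/C=C(\C)CCC=C(C)C)C(O)CC(c1ccccc1)O2
F3 | step 5 | racemic 6-geranyl-5,7-dimethoxy-2-phenylchroman-4-one | COc1cc2c(c(OC)c1C/C=C(\C)CCC=C(C)C)C(=O)CC(c1ccccc1)O2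
F4 | step 5 | (2R,4R)-6-geranyl-5,7-dimethoxy-2-phenylchroman-4-ol | COc1cc2c(c(OC)c1C/C=C(\C)CCC=C(C)C)[C@H](O)C[C@H](c1ccccc1)O2
F0 | step 6 | none | none
F5 | step 2 | 1,3-dimethoxybenzene (purchased) | COc1cccc(OC)c1
F6 | step 2 | 2,6-dimethoxyphenyllithium | [Li]c1c(OC)cccc1OC
F7 | step 2 | 2-geranyl-1,3-dimethoxybenzene | COc1cccc(OC)c1C/C=C(\C)CCC=C(C)C
F8 | step 2 | 2-(4-geranyl-3,5-dimethoxyphenyl)-4,4,5,5-tetramethyl-1,3,2-dioxaborolane | COc1cc(B2OC(C)(C)C(C)(C)O2)cc(OC)c1C/C=C(\C)CCC=C(C)C
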